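**Remarks on the chemistry**
- Bicyclic compounds carry labdane locants (ring A: C1–C5, C10; ring B: C5–C10; side chain C11–C16 on C9; C17 on C8; C18/C19 on C4; C20 on C10). α is the face of H5, β the face of C20.
- Correction: the C9 substituent of the cyclopropanation substrate and of its product is a 4-(trimethylsilyl)but-3-yn-1-yl group (C11–C14). The five-carbon pentynyl nucleophile used earlier also supplies C9, so the chain on C9 is not a pentynyl group.
- Correction: the key-step product of the third alternative has no C17 and is named as a 17-norlabdane.
- Assumption: the (R,R) ligand in step 3 gives the (S) centre; if the sense of induction is the opposite, the (S,S) ligand is used and nothing else changes.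
- Design changes to the usual sequence: hydroboration is done before the enone and the alkyne exist; the cyclopropyl ketone is opened with SmI2 and not with a dissolving metal, because a silylalkyne is carried; the acid is carried as an allyl ester so that the 2β-acetate never meets hydroxide.

## Structural features

The target is a labdane: a trans-fused decalin with a gem-dimethyl group at C4, an angular methyl (C20) at C10, an exocyclic methylene (C17) at C8 and, on C9, a chain C11–C12 ending in an (E)-3-methylbut-2-enoic acid unit (C13=C14, C15 acid). It has four stereocentres, C2, C5, C9 and C10, of which C5, C10 and C9 are contiguous and C10 is quaternary; H5 and H9 are α, while C20, the side chain and the 2-acetoxy group are β. The 2β-oxygen is axial and 1,3-syn-axial to both the 4β-methyl (C19) and C20, so the acetate is hindered and its alcohol is the less stable C2 epimer. Fragile groups are the exocyclic C8=C17 alkene (it migrates into the ring under acid), the secondary acetate (base-labile, yet it must coexist with a free acid) and the geometry of the trisubstituted enoate. The real difficulty is the quaternary C10 trans to H5 and next to C9, combined with an oxygen on the more crowded β face of ring A. The key step exploits the fact that O2 and C20 are cis and separated only by C1: in a ring A allylic alcohol with a C1=C10 double bond, the 2β-hydroxyl can deliver a methylene to C10 on its own face. The extra C1–C20 bond made at the same time lies next to C2 and can be cut once C2 is a ketone.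

## Logic of the disconnections

**32 ⇒ 31.** The C15–O allyl bond is cut. The acid is freed last under neutral palladium conditions because acetate and ester cannot be told apart by hydroxide. Nothing is simplified structurally; the demand is a deallylation that leaves the acetate and the exocyclic alkene alone.

**31 ⇒ 29 + 3.** C13–C16 and C14–C15 are cut. The (E)-trisubstituted enoate is traced to a terminal alkyne, because syn-carbometalation fixes the geometry. The side chain shrinks to a butynyl group that is inert through most earlier steps. The forward step must methylaluminate regioselectively in the presence of an acetate and a 1,1-disubstituted alkene, and the alkenylalane must be acylated directly.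

**29 ⇒ 28 ⇒ 27 ⇒ 26.** C8=C17 is cut and C8 is taken back to a silyl-protected alcohol. The alkene is introduced late so that it never meets carbenoid, hydride or acid, and the C8 oxygen is the one the ring B closure produces. The demand is a non-basic methylenation of a hindered, epimerisable ketone, and one fluoride step that removes both silyl groups.

**26 ⇒ 25 ⇒ 24.** The acetyl C–O bond and the C2–H bond are cut. The axial alcohol is reachable only by kinetic hydride delivery from the α face, and the ketone is what the ring opening leaves. The demand is equatorial hydride attack and acylation of a hindered axial hydroxyl.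

**24 ⇒ 23 ⇒ 22.** Retrosynthetically C1–C20 is reconnected: the angular methyl is read as the remnant of a cyclopropane fused at C1–C10, whose exocyclic bond is activated by the C2 carbonyl. The quaternary-centre problem becomes a facial-selectivity problem on an alkene. The forward scission must cut only the exocyclic bond and spare the alkyne.

**22 ⇒ 20 + 21 (key).** C10–C20 and C1–C20 are cut. This removes the quaternary centre and two stereocentres and leaves a planar C1=C10 alkene with one controlling carbinol. The forward step needs complete syn delivery from the 2β-hydroxyl.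

**20 ⇒ 19 ⇒ 18.** The C2–H bond and the O–Si bond are cut. The directing alcohol comes from the enone, and the C8 oxygen is capped so that it can neither direct the carbenoid nor be confused with O2 later. The demand is 1,2-reduction from the α face.

**18 ⇒ 17.** C8–C9 is cut (ring B). C9 is the γ-carbon of the ring A enone and C8 bears oxygen, which is a vinylogous aldol retron. The bicycle becomes a monocycle with a single stereocentre (C5). The demand is γ-selectivity over the α and α′ positions, equatorial placement of both new substituents, and an untouched C5.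

**17 ⇒ 16 ⇒ 8 + 12.** C9–C10 is cut with 1,3-carbonyl transposition, and C8 is taken back to the alcohol. A β-alkyl enone with a γ-stereocentre is the retron of an alkylative enone transposition, and the cut joins the alkynyl chain convergently. The demand is 1,2-addition to a hindered carbonyl without enolisation.

**8 ⇒ 6 ⇒ 5 ⇒ 2 + 3.** The C8–O bond (hydroboration) and the C5–C6 bond (allylation) are cut. The allyl group is a three-carbon aldehyde equivalent (C6–C8), and C5 is the only centre set by reagent control. The demand is enantioselective formation of a tertiary α′ centre next to a quaternary carbon.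

**2 ⇒ 1 and 12 ⇒ 11 ⇒ 9.** The enol ether C–O bond, the C–I bond and the C–Si bond are cut. 1 supplies C1–C5, C10, C18 and C19; 9 supplies C9 and C11–C14. These are standard functional-group steps with no selectivity demand.

## Other disconnections considered

**Alternative 1:** The cut removes the ring-fusion bond C5–C10 together with C8–C9, opening both rings to the acyclic triene A2 (methyl (2E,8E,10E)-5-(tert-butyldimethylsilyloxy)-12-(4-methoxybenzyloxy)-3,7,7-trimethyldodeca-2,8,10-trienoate). In the forward sense, heating A2 or activating its enoate with a Lewis acid would let the C5=C6–C7=C8 diene add to the C9=C10 enoate in an intramolecular Diels–Alder reaction. The product would be the trans-fused octalin A1 (2α-silyloxy, 8β-CH2OPMB, 9β-CO2Me, C6=C7).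
- In its favour: one suprafacial step would make both rings, the quaternary C10 and four stereocentres (C5, C8, C9, C10) with no sacrificial bond, from a linear precursor whose only stereocentre is C2.
- Against it here: the dienophile is a β,β-disubstituted enoate and the diene terminus C5 sits next to quaternary C4, so the reaction should be slow and its trans/cis-fusion preference rests on small energy differences.
- Against it here: C2 arrives α and must be inverted; C6=C7 must be hydrogenated before C8=C17 exists; the C8 CH2O group must be eliminated to the methylene; and the C9 ester must be extended by five carbons through hindered C11.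
- Comparison: on structure the alternative is the better plan at the key step (two ring bonds and four stereocentres against one skeletal bond and two stereocentres). On mechanism both are concerted, but the directed cyclopropanation has one strongly favoured pathway. On step economy the long sequence after the cycloaddition is expected to cancel the gain, so the alternative is at best equal.

**Alternative 2:** The cut is C9–C10, paid for with a temporary C1–C11 bond. The precursor is the enone A4 (3,5,5-trimethyl-4-{2-[2-((E)-5-(trimethylsilyl)pent-1-en-4-yn-1-yl)-1,3-dioxolan-2-yl]ethyl}cyclohex-2-en-1-one), in which C20 is already the β-methyl of the enone. Irradiation near 350 nm would add C1=C10 across C9=C11 to give the tricyclic photoadduct A3, and the C1–C11 bond would then be cleaved reductively next to the C2 ketone.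
- In its favour: C20 needs no separate step, ring B and the quaternary centre form under neutral conditions, and C2 and C8 arrive at the right oxidation levels.
- Against it here: the triplet 1,4-diradical pathway is stepwise and the first bond closes a six-membered ring, so neither the attacked face of C10 nor straight versus crossed regiochemistry is enforced.
- Against it here: the cis-fused cyclobutane necessarily puts C11 on C9 anti to C20 (9-epi), to be corrected later by equilibration through a C8 ketone.
- Against it here: reductive scission of an unactivated cyclobutyl ketone is much less favourable than that of a cyclopropyl ketone, so ketone reduction would compete.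
- Comparison: it is better in that its key step forms a real ring bond of the target. It is equal in using one sacrificial bond next to the C2 carbonyl and in needing the same late reduction and acetylation at C2. It is weaker in mechanistic predictability. It would be a few steps shorter only if both the photochemical step and the scission behaved.

**Alternative 3:** The cut is C3–C4 in ring A, with C4–C5–C6–C7 recognised as the cyclobutane of a pinane. The precursor is the verbenone-derived ketone A6 (methyl (E)-5-{4-[2-(tert-butyldimethylsilyloxy)prop-2-en-1-yl]-4,6,6-trimethyl-2-oxobicyclo[3.1.1]heptan-3-yl}-3-methylpent-2-enoate). Catalytic t-BuMe2SiOTf would silylate the C8 carbonyl, the C4–C7 bond would ionise to a tertiary C4 cation and a C7=C8 enol silane, and C3 of the tethered silyl enol ether would trap the cation and pass its silyl group on. The product would be A5 (methyl 9-epi-2-oxo-8-(tert-butyldimethylsilyloxy)-17-norlabda-7,13E-dien-15-oate).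
- In its favour: C5 comes from the chiral pool and C10 from a conjugate addition anti to the gem-dimethyl bridge; the side chain is complete; C2 and C8 are differentiated.
- Against it here: pinane-derived tertiary cations usually lose a proton to an isopropenyl or isopropylidene group, and the closure must outrun this while joining a quaternary carbon to C3.
- Against it here: the terminal enol silane must be made selectively beside the ring ketone, and C9 emerges epimeric and must be equilibrated after the C8 ketone is unmasked.
- Comparison: on step economy this is the better plan, likely the shortest of the four. On structure it is equal or better, since strain release builds ring A with no added sacrificial carbon. It is equal in needing the same α-face hydride reduction for the 2β-oxygen. On mechanistic security the directed cyclopropanation is the safer key step.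

Key step: step 12

## Route

Step 1
Reactants: 1 dimedone
Product: 2 3-isobutoxy-5,5-dimethylcyclohex-2-en-1-one
Conditions: i-BuOH, TsOH·H2O (cat.), toluene, reflux, Dean–Stark
Reagents that add atoms: 2-methylpropan-1-ol, CC(C)CO
Why: Acid-catalysed enol etherification of a symmetrical 1,3-dione, driven by azeotropic removal of water; the symmetry of 1 removes any regiochemical question.

Step 2
Reactants: 2 3-isobutoxy-5,5-dimethylcyclohex-2-en-1-one; 3 allyl chloroformate
Product: 5 allyl 5-isobutoxy-3,3-dimethylcyclohexa-1,5-dien-1-yl carbonate, via lithium dienolate 4 (not isolated)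
Conditions: LiN(i-Pr)2, THF, −78 °C; TMEDA; then 3, −78 → −40 °C
Reagents that add atoms: none
Why: Kinetic deprotonation at the α′-methylene gives the cross-conjugated dienolate, and the hard chloroformate with TMEDA should favour O-acylation to the enol carbonate. Any C-acylated allyl β-keto ester is expected to enter step 3 through the same palladium enolate.

Step 3
Reactants: 5 allyl 5-isobutoxy-3,3-dimethylcyclohexa-1,5-dien-1-yl carbonate
Product: 6 (S)-6-allyl-3-isobutoxy-5,5-dimethylcyclohex-2-en-1-one
Conditions: Pd2(dba)3·CHCl3 (2.5 mol %), (R,R)-N,N′-(9,10-dihydro-9,10-ethanoanthracene-11,12-diyl)bis[2-(diphenylphosphino)benzamide] (5.5 mol %), 1,4-dioxane, 23 °C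
Reagents that add atoms: none
Why: Decarboxylative asymmetric allylic alkylation (Tsuji–Trost type): zerovalent palladium ionises the allyl carbonate, CO2 is lost, and the chiral bisphosphine decides which face of the enolate carbon attacks the π-allyl unit, setting C5 (labdane) as (S). The neutral medium should keep the new tertiary centre next to the carbonyl from epimerising.

Step 4
Reactants: 6 (S)-6-allyl-3-isobutoxy-5,5-dimethylcyclohex-2-en-1-one
Product: 8 (S)-6-(3-hydroxypropyl)-3-isobutoxy-5,5-dimethylcyclohex-2-en-1-one, via alkylborane 7 (not isolated)
Conditions: 9-BBN, THF, 0 °C → rt; then NaBO3·4H2O, H2O, rt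
Reagents that add atoms: sodium perborate tetrahydrate (NaBO3·4H2O), [Na+].[Na+].O[B-]1(O)OO[B-](O)(O)OO1
Why: Anti-Markovnikov hydroboration–oxidation of the monosubstituted alkene; 9-BBN should ignore the poorly electrophilic vinylogous ester, and no enone or alkyne is present yet. Perborate oxidises the C–B bond with retention at near-neutral pH, which protects the α′ centre.

Step 5
Reactants: 9 pent-4-yn-1-ol
Product: 11 5-(trimethylsilyl)pent-4-yn-1-ol, via bis-silyl compound 10 (not isolated)
Conditions: n-BuLi (2.2 equiv), THF, −78 °C; Me3SiCl (2.3 equiv), −78 °C → rt; then 1 M HCl, rt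
Reagents that add atoms: chlorotrimethylsilane, C[Si](C)(C)Cl
Why: Double deprotonation and double silylation, followed by selective acid hydrolysis of the labile O–Si bond; the C–Si bond of the alkynylsilane is stable to dilute acid.

Step 6
Reactants: 11 5-(trimethylsilyl)pent-4-yn-1-ol
Product: 12 (5-iodopent-1-yn-1-yl)trimethylsilane
Conditions: I2, PPh3, imidazole, CH2Cl2, 0 °C → rt
Reagents that add atoms: iodine, II
Why: Appel-type iodination of an unhindered primary alcohol through its alkoxyphosphonium salt.

Step 7
Reactants: 8 (S)-6-(3-hydroxypropyl)-3-isobutoxy-5,5-dimethylcyclohex-2-en-1-one; 12 (5-iodopent-1-yn-1-yl)trimethylsilane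
Product: 16 (S)-4-(3-hydroxypropyl)-5,5-dimethyl-3-[5-(trimethylsilyl)pent-4-yn-1-yl]cyclohex-2-en-1-one, via silyl ether 13 (not isolated), via organolithium 14 (not isolated), via carbinol adduct 15 (not isolated)
Conditions: 8, Me3SiCl, Et3N, CH2Cl2, 0 °C, filter, concentrate; 12, t-BuLi (2.1 equiv), Et2O–pentane, −78 °C; CeCl3, THF, −78 °C; add 13, −78 → 0 °C; then 1 M HCl, THF, rt
Reagents that add atoms: none
Why: Stork–Danheiser alkylative 1,3-carbonyl transposition: 1,2-addition to the vinylogous ester carbonyl, then aqueous acid hydrolyses the enol ether, eliminates water and removes the transient O-silyl group. The organocerium reagent suppresses α-deprotonation of the hindered ketone, and excess water captures the allyl oxocarbenium ion before it can lose the C5 proton, so C5 is retained. The lithium reagent is kept at −78 °C to prevent carbolithiation of its own silylalkyne.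

Step 8
Reactants: 16 (S)-4-(3-hydroxypropyl)-5,5-dimethyl-3-[5-(trimethylsilyl)pent-4-yn-1-yl]cyclohex-2-en-1-one
Product: 17 3-{(1S)-6,6-dimethyl-4-oxo-2-[5-(trimethylsilyl)pent-4-yn-1-yl]cyclohex-2-en-1-yl}propanal
Conditions: DMP, CH2Cl2, 0 °C → rt
Reagents that add atoms: none
Why: Dess–Martin oxidation of a primary alcohol to the aldehyde under near-neutral conditions that leave the enone and the alkynylsilane alone.

Step 9
Reactants: 17 3-{(1S)-6,6-dimethyl-4-oxo-2-[5-(trimethylsilyl)pent-4-yn-1-yl]cyclohex-2-en-1-yl}propanal
Product: 18 8α-hydroxy-14-(trimethylsilyl)-15,16,17,20-tetranorlabd-1(10)-en-13-yn-2-one (5α-H, 9α-H, side chain 9β)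
Conditions: DBU (0.5 equiv), MeCN (0.01 M), 0 °C → rt
Reagents that add atoms: none
Why: Intramolecular vinylogous aldol addition: reversible γ-deprotonation at C9 gives the extended dienolate, which closes ring B on the aldehyde; 3-alkyl-5,5-dimethylcyclohexenones are known to react with aldehydes at the exocyclic γ-carbon, and the α′-aldol at neopentyl C3 is reversible. Under equilibrating conditions C9 and C8 should settle with the chain and the hydroxyl both equatorial on the chair of ring B (9β, 8α). The amidine base does not attack the alkynylsilane, and high dilution limits aldehyde self-condensation.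

Step 10
Reactants: 18 8α-hydroxy-14-(trimethylsilyl)-15,16,17,20-tetranorlabd-1(10)-en-13-yn-2-one
Product: 19 8α-(tert-butyldimethylsilyloxy)-14-(trimethylsilyl)-15,16,17,20-tetranorlabd-1(10)-en-13-yn-2-one
Conditions: t-BuMe2SiCl, imidazole, DMF, rt
Reagents that add atoms: tert-butyldimethylsilyl chloride, CC(C)(C)[Si](C)(C)Cl
Why: Standard silylation of an equatorial secondary alcohol; the bulky ether blocks retro-aldol cleavage and keeps O8 from binding zinc in step 12.

Step 11
Reactants: 19 8α-(tert-butyldimethylsilyloxy)-14-(trimethylsilyl)-15,16,17,20-tetranorlabd-1(10)-en-13-yn-2-one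
Product: 20 8α-(tert-butyldimethylsilyloxy)-14-(trimethylsilyl)-15,16,17,20-tetranorlabd-1(10)-en-13-yn-2β-ol
Conditions: LiBH(s-Bu)3, THF, −78 °C
Reagents that add atoms: none
Why: The β,β-disubstituted enone should undergo 1,2-reduction, not conjugate reduction. The bulky hydride attacks equatorially from the α face, because the β face of C2 is blocked by the pseudoaxial 4β-methyl, giving the pseudoaxial 2β-alcohol.

Step 12
Reactants: 20 8α-(tert-butyldimethylsilyloxy)-14-(trimethylsilyl)-15,16,17,20-tetranorlabd-1(10)-en-13-yn-2β-ol; 21 diiodomethane
Product: 22 8α-(tert-butyldimethylsilyloxy)-14-(trimethylsilyl)-1β,20-cyclo-15,16,17-trinorlabd-13-yn-2β-ol (1β,10β-methano adduct)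
Conditions: Et2Zn (5 equiv), 21 (10 equiv), CH2Cl2, −10 °C → rt
Reagents that add atoms: none
Why: Et2Zn converts the 2β-hydroxyl into an ethylzinc alkoxide, and exchange with CH2I2 gives an alkoxide-bound iodomethylzinc carbenoid that transfers CH2 to C1=C10 through a concerted butterfly-type transition state on the face bearing the oxygen. The closest known reaction type is the hydroxyl-directed Simmons–Smith cyclopropanation (Et2Zn/CH2I2 variant) of cyclohex-2-en-1-ols, including ring-fusion alkenes of octalinols and steroidal allylic alcohols. The one ring closed is the cyclopropane C1–C10–C20, formed by a [2+1] methylene transfer in which C1–C20 and C10–C20 arise together, so no open intermediate can rotate or rearrange. The new stereocentres C10 (quaternary) and C1 are both controlled by the C2 carbinol: syn delivery puts C20 on the β face, cis to O2 and anti to H5, which is the trans ring fusion of the target. Facial selectivity is secured by zinc–alkoxide coordination, which should accelerate the β-face pathway well beyond the undirected one even though the axial 4β-methyl is 1,3 to C10. Chemoselectivity is secured because the only other π system is a silylalkyne, which electrophilic zinc carbenoids leave alone. The 8α-oxygen is a bulky silyl ether, so it cannot bind zinc and steer the carbenoid to the α face. Low temperature and short exposure limit ionisation of the allylic alkoxide by ZnI2.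

Step 13
Reactants: 22 8α-(tert-butyldimethylsilyloxy)-14-(trimethylsilyl)-1β,20-cyclo-15,16,17-trinorlabd-13-yn-2β-ol
Product: 23 8α-(tert-butyldimethylsilyloxy)-14-(trimethylsilyl)-1β,20-cyclo-15,16,17-trinorlabd-13-yn-2-one
Conditions: DMP, CH2Cl2, rt
Reagents that add atoms: none
Why: Dess–Martin oxidation of the cyclopropyl carbinol to the cyclopropyl ketone without opening the three-membered ring.

Step 14
Reactants: 23 8α-(tert-butyldimethylsilyloxy)-14-(trimethylsilyl)-1β,20-cyclo-15,16,17-trinorlabd-13-yn-2-one
Product: 24 8α-(tert-butyldimethylsilyloxy)-14-(trimethylsilyl)-15,16,17-trinorlabd-13-yn-2-one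
Conditions: SmI2 (2.5 equiv), HMPA, t-BuOH (2 equiv), THF, −78 → 0 °C
Reagents that add atoms: none
Why: Reductive ring opening of a cyclopropyl ketone: divalent samarium forms the ketyl, the exocyclic C1–C20 bond (the one that overlaps with the carbonyl π system) breaks, and a second electron and a proton turn C20 into the 10β-methyl and C2 back into the ketone. SmI2 is chosen because it leaves the silylalkyne and the silyl ether untouched, which a dissolving metal might not.

Step 15
Reactants: 24 8α-(tert-butyldimethylsilyloxy)-14-(trimethylsilyl)-15,16,17-trinorlabd-13-yn-2-one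
Product: 25 8α-(tert-butyldimethylsilyloxy)-14-(trimethylsilyl)-15,16,17-trinorlabd-13-yn-2β-ol
Conditions: LiBH(s-Bu)3, THF, −78 °C
Reagents that add atoms: none
Why: Hydride reduction under steric approach control: the β face of C2 is blocked by the two syn-axial methyls (C19, C20), so the bulky hydride enters equatorially from the α face and gives the axial 2β-alcohol.

Step 16
Reactants: 25 8α-(tert-butyldimethylsilyloxy)-14-(trimethylsilyl)-15,16,17-trinorlabd-13-yn-2β-ol
Product: 26 2β-acetoxy-8α-(tert-butyldimethylsilyloxy)-14-(trimethylsilyl)-15,16,17-trinorlabd-13-yne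
Conditions: Ac2O, Et3N, DMAP (cat.), CH2Cl2, rt → 40 °C
Reagents that add atoms: acetic anhydride, CC(=O)OC(C)=O
Why: DMAP-catalysed acylation, which is effective for hindered axial secondary alcohols; the acetate is the final C2 group and also masks O2 during the C8 oxidation.

Step 17
Reactants: 26 2β-acetoxy-8α-(tert-butyldimethylsilyloxy)-14-(trimethylsilyl)-15,16,17-trinorlabd-13-yne
Product: 27 2β-acetoxy-15,16,17-trinorlabd-13-yn-8α-ol
Conditions: Bu4NF, AcOH, THF, rt → 45 °C
Reagents that add atoms: none
Why: Fluoride cleaves both the O–Si bond at C8 and the alkynyl C–Si bond in one operation; buffering with acetic acid should protect the acetate from basic fluoride.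

Step 18
Reactants: 27 2β-acetoxy-15,16,17-trinorlabd-13-yn-8α-ol
Product: 28 2β-acetoxy-15,16,17-trinorlabd-13-yn-8-one
Conditions: DMP, CH2Cl2, rt
Reagents that add atoms: none
Why: Dess–Martin oxidation of the secondary alcohol; C9 is now α to a ketone, but the equatorial 9β chain is already the more stable arrangement.

Step 19
Reactants: 28 2β-acetoxy-15,16,17-trinorlabd-13-yn-8-one
Product: 29 2β-acetoxy-15,16-dinorlabd-8(17)-en-13-yne
Conditions: Zn, CH2Br2, TiCl4, THF–CH2Cl2, 0 °C → rt
Reagents that add atoms: dibromomethane, BrCBr
Why: Takai–Lombardo methylenation: a non-basic gem-dimetallic reagent that methylenates hindered, enolisable ketones and is expected to spare the acetate and the terminal alkyne.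

Step 20
Reactants: 29 2β-acetoxy-15,16-dinorlabd-8(17)-en-13-yne; 3 allyl chloroformate
Product: 31 allyl 2β-acetoxylabda-8(17),13E-dien-15-oate, via alkenylalane 30 (not isolated)
Conditions: Me3Al (3 equiv), Cp2ZrCl2 (0.5 equiv), CH2Cl2, 0 °C → rt; then 3, 0 °C → rt
Reagents that add atoms: trimethylaluminium, C[Al](C)C
Why: Negishi zirconium-catalysed carboalumination: syn addition of Me–Al places the methyl on C13 and aluminium on C14, and direct acylation of the alkenylalane by the chloroformate proceeds with retention, so the enoate is E. The 1,1-disubstituted C8=C17 alkene is inert to this reagent.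

Step 21
Reactants: 31 allyl 2β-acetoxylabda-8(17),13E-dien-15-oate
Product: 32 2β-acetoxylabda-8(17),13E-dien-15-oic acid
Conditions: Pd(PPh3)4 (5 mol %), morpholine, THF, rt
Reagents that add atoms: none
Why: Tsuji–Trost deallylation: zerovalent palladium ionises the allyl ester and morpholine traps the π-allyl unit, freeing the acid under neutral conditions that leave the non-allylic acetate, the exocyclic alkene and the enoate geometry untouched.

## Compound list

1 | dimedone (5,5-dimethylcyclohexane-1,3-dione) | CC1(C)CC(=O)CC(=O)C1 | starting material
2 | 3-isobutoxy-5,5-dimethylcyclohex-2-en-1-one | CC(C)COC1=CC(=O)CC(C)(C)C1 | intermediate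
3 | allyl chloroformate | C=CCOC(=O)Cl | starting material
4 | lithium 5-isobutoxy-3,3-dimethylcyclohexa-1,5-dien-1-olate | [Li]OC1=CC(C)(C)CC(OCC(C)C)=C1 | intermediate
5 | allyl 5-isobutoxy-3,3-dimethylcyclohexa-1,5-dien-1-yl carbonate | C=CCOC(=O)OC1=CC(C)(C)CC(OCC(C)C)=C1 | intermediate
6 | (S)-6-allyl-3-isobutoxy-5,5-dimethylcyclohex-2-en-1-one | C=CC[C@@H]1C(=O)C=C(OCC(C)C)CC1(C)C | intermediate
7 | 9-{3-[(1S)-4-isobutoxy-6,6-dimethyl-2-oxocyclohex-3-en-1-yl]propyl}-9-borabicyclo[3.3.1]nonane | B1(CCC[C@@H]2C(=O)C=C(OCC(C)C)CC2(C)C)C3CCCC1CCC3 | intermediate
8 | (S)-6-(3-hydroxypropyl)-3-isobutoxy-5,5-dimethylcyclohex-2-en-1-one | OCCC[C@@H]1C(=O)C=C(OCC(C)C)CC1(C)C | intermediate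
9 | pent-4-yn-1-ol | C#CCCCO | starting material
10 | trimethyl{[5-(trimethylsilyl)pent-4-yn-1-yl]oxy}silane | C[Si](C)(C)C#CCCCO[Si](C)(C)C | intermediate
11 | 5-(trimethylsilyl)pent-4-yn-1-ol | C[Si](C)(C)C#CCCCO | intermediate
12 | (5-iodopent-1-yn-1-yl)trimethylsilane | C[Si](C)(C)C#CCCCI | intermediate
13 | (S)-3-isobutoxy-5,5-dimethyl-6-[3-(trimethylsilyloxy)propyl]cyclohex-2-en-1-one | C[Si](C)(C)OCCC[C@@H]1C(=O)C=C(OCC(C)C)CC1(C)C | intermediate
14 | [5-(trimethylsilyl)pent-4-yn-1-yl]lithium | [Li]CCCC#C[Si](C)(C)C | intermediate
15 | (6S)-3-isobutoxy-5,5-dimethyl-1-[5-(trimethylsilyl)pent-4-yn-1-yl]-6-[3-(trimethylsilyloxy)propyl]cyclohex-2-en-1-ol (either configuration at C1; present as its metal alkoxide) | C[Si](C)(C)OCCC[C@@H]1C(O)(CCCC#C[Si](C)(C)C)C=C(OCC(C)C)CC1(C)C | intermediate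
16 | (S)-4-(3-hydroxypropyl)-5,5-dimethyl-3-[5-(trimethylsilyl)pent-4-yn-1-yl]cyclohex-2-en-1-one | OCCC[C@@H]1C(CCCC#C[Si](C)(C)C)=CC(=O)CC1(C)C | intermediate
17 | 3-{(1S)-6,6-dimethyl-4-oxo-2-[5-(trimethylsilyl)pent-4-yn-1-yl]cyclohex-2-en-1-yl}propanal | O=CCC[C@@H]1C(CCCC#C[Si](C)(C)C)=CC(=O)CC1(C)C | intermediate
18 | 8α-hydroxy-14-(trimethylsilyl)-15,16,17,20-tetranorlabd-1(10)-en-13-yn-2-one (5α-H, 9α-H) | O[C@@H]1CC[C@H]2C(C)(C)CC(=O)C=C2[C@H]1CCC#C[Si](C)(C)C | intermediate
19 | 8α-(tert-butyldimethylsilyloxy)-14-(trimethylsilyl)-15,16,17,20-tetranorlabd-1(10)-en-13-yn-2-one | CC(C)(C)[Si](C)(C)O[C@@H]1CC[C@H]2C(C)(C)CC(=O)C=C2[C@H]1CCC#C[Si](C)(C)C | intermediate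
20 | 8α-(tert-butyldimethylsilyloxy)-14-(trimethylsilyl)-15,16,17,20-tetranorlabd-1(10)-en-13-yn-2β-ol | CC(C)(C)[Si](C)(C)O[C@@H]1CC[C@H]2C(C)(C)C[C@@H](O)C=C2[C@H]1CCC#C[Si](C)(C)C | intermediate
21 | diiodomethane | ICI | starting material
22 | 8α-(tert-butyldimethylsilyloxy)-14-(trimethylsilyl)-1β,20-cyclo-15,16,17-trinorlabd-13-yn-2β-ol | CC(C)(C)[Si](C)(C)O[C@@H]1CC[C@H]2C(C)(C)C[C@@H](O)[C@H]3C[C@]32[C@H]1CCC#C[Si](C)(C)C | intermediate
23 | 8α-(tert-butyldimethylsilyloxy)-14-(trimethylsilyl)-1β,20-cyclo-15,16,17-trinorlabd-13-yn-2-one | CC(C)(C)[Si](C)(C)O[C@@H]1CC[C@H]2C(C)(C)CC(=O)[C@H]3C[C@]32[C@H]1CCC#C[Si](C)(C)C | intermediate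
24 | 8α-(tert-butyldimethylsilyloxy)-14-(trimethylsilyl)-15,16,17-trinorlabd-13-yn-2-one (10β-methyl, 5α-H) | CC(C)(C)[Si](C)(C)O[C@@H]1CC[C@H]2C(C)(C)CC(=O)C[C@]2(C)[C@H]1CCC#C[Si](C)(C)C | intermediate
25 | 8α-(tert-butyldimethylsilyloxy)-14-(trimethylsilyl)-15,16,17-trinorlabd-13-yn-2β-ol | CC(C)(C)[Si](C)(C)O[C@@H]1CC[C@H]2C(C)(C)C[C@@H](O)C[C@]2(C)[C@H]1CCC#C[Si](C)(C)C | intermediate
26 | 2β-acetoxy-8α-(tert-butyldimethylsilyloxy)-14-(trimethylsilyl)-15,16,17-trinorlabd-13-yne | CC(C)(C)[Si](C)(C)O[C@@H]1CC[C@H]2C(C)(C)C[C@@H](OC(C)=O)C[C@]2(C)[C@H]1CCC#C[Si](C)(C)C | intermediate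
27 | 2β-acetoxy-15,16,17-trinorlabd-13-yn-8α-ol | O[C@@H]1CC[C@H]2C(C)(C)C[C@@H](OC(C)=O)C[C@]2(C)[C@H]1CCC#C | intermediate
28 | 2β-acetoxy-15,16,17-trinorlabd-13-yn-8-one | O=C1CC[C@H]2C(C)(C)C[C@@H](OC(C)=O)C[C@]2(C)[C@H]1CCC#C | intermediate
29 | 2β-acetoxy-15,16-dinorlabd-8(17)-en-13-yne | C=C1CC[C@H]2C(C)(C)C[C@@H](OC(C)=O)C[C@]2(C)[C@H]1CCC#C | intermediate
30 | [2β-acetoxy-15-norlabda-8(17),13E-dien-14-yl]dimethylalane | C=C1CC[C@H]2C(C)(C)C[C@@H](OC(C)=O)C[C@]2(C)[C@H]1CC/C(C)=C/[Al](C)C | intermediate
31 | allyl 2β-acetoxylabda-8(17),13E-dien-15-oate | C=C1CC[C@H]2C(C)(C)C[C@@H](OC(C)=O)C[C@]2(C)[C@H]1CC/C(C)=C/C(=O)OCC=C | intermediate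
32 | 2β-acetoxylabda-8(17),13E-dien-15-oic acid (CNP0255148.2) | C=C1CC[C@H]2C(C)(C)C[C@@H](OC(C)=O)C[C@]2(C)[C@H]1CC/C(C)=C/C(=O)O | target

## Step count and least certain steps

Total: 21 steps. Longest linear sequence: 19 steps (steps 1–4 and 7–21, from 1); steps 5–6 are a two-step branch that supplies 12.

**Step 12 (key step).** The most likely failure is slow methylene transfer to the hindered ring-fusion alkene, whose β face also carries the axial 4β-methyl. That would leave time for ZnI2-promoted ionisation of the pseudoaxial allylic alkoxide (elimination to a diene) or for O-methylation. The fallback changes the carbenoid class: a samarium carbenoid made from samarium amalgam (Sm with HgCl2) and CH2ICl in THF, −78 °C → rt. It is generated and consumed on the metal alkoxide in a medium that is not Lewis acidic, and it reacts only with allylic alcohols, including highly substituted ones. The fallback sets out from 20 and returns at 22 with no new compound.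

**Step 9.** The risk is loss of regiocontrol among the γ (C9), α′ (C3) and α (C1) enolate pathways, together with aldehyde self-condensation, vinylogous dehydration to a dienone and slow erosion of C5 through the C5 dienolate on long exposure to base. The fallback replaces equilibrating base catalysis with template-directed kinetic deprotonation. Compound 17 is complexed with Al(OC6H3-2,6-Ph2)3 (2.2 equiv, from Me3Al and 2,6-diphenylphenol) in toluene at −78 °C and then treated with LiN(i-Pr)2. The bulky aluminium phenoxide shields the carbons next to the ketone and activates the aldehyde, so only the exposed C9 proton is removed and the aldol occurs at γ. It sets out from 17 and returns at 18 with no new compound.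

**Step 3.** The risk is erosion of enantiopurity by proton transfer between the palladium enolate and the product (which has a tertiary centre α to the carbonyl), and an uncertain level of induction at an enolate carbon next to a quaternary centre. The fallback gives up catalysis for resolution. Compound 2 is alkylated with LiN(i-Pr)2 and allyl bromide to give racemic 6-allyl-3-isobutoxy-5,5-dimethylcyclohex-2-en-1-one F1, and the enantiomers are separated by preparative chromatography on a chiral stationary phase. It sets out from 2 and returns at 6; the unwanted enantiomer could in principle be racemised with base and recycled.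

**Step 14.** The risk is capture of the transient C20 radical by the tethered alkyne (6-exo-dig) before the second electron transfer, together with over-reduction or pinacol coupling of the ketone. The fallback opens the ring by a polar route. Compound 23 is treated with Me3SiCl/NaI in MeCN at 0 °C for a short time to spare the silyl ether; iodide attacks C20 in a homoconjugate sense and aqueous work-up gives the 20-iodo ketone 8α-(tert-butyldimethylsilyloxy)-20-iodo-14-(trimethylsilyl)-15,16,17-trinorlabd-13-yn-2-one F2. Reduction with Bu3SnH/AIBN in toluene at 80 °C, at high stannane concentration so that hydrogen transfer outruns cyclisation, then gives 24. It sets out from 23 and returns at 24.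

**Step 20.** The risk is attack of the organoaluminium and zirconium species on the acetate, partial metalation of the terminal alkyne and incomplete acylation of the alkenylalane. The fallback avoids organoaluminium reagents. Compound 29 is hydrated in the Markovnikov sense (Ph3PAuNTf2 cat., aqueous dioxane) to the methyl ketone 2β-acetoxy-15-norlabd-8(17)-en-13-one F3. Horner–Wadsworth–Emmons olefination with allyl (diethoxyphosphoryl)acetate and NaH in THF then gives 31. The price is lower geometric control: the allyl (13Z)-ester F4 is expected as a minor isomer and must be separated. It sets out from 29 and returns at 31.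

## Further compounds

F0 | step 12 | none | none
F0 | step 9 | none | none
F1 | step 3 | racemic 6-allyl-3-isobutoxy-5,5-dimethylcyclohex-2-en-1-one | C=CCC1C(=O)C=C(OCC(C)C)CC1(C)C
F2 | step 14 | 8α-(tert-butyldimethylsilyloxy)-20-iodo-14-(trimethylsilyl)-15,16,17-trinorlabd-13-yn-2-one | CC(C)(C)[Si](C)(C)O[C@@H]1CC[C@H]2C(C)(C)CC(=O)C[C@]2(CI)[C@H]1CCC#C[Si](C)(C)C
F3 | step 20 | 2β-acetoxy-15-norlabd-8(17)-en-13-one | C=C1CC[C@H]2C(C)(C)C[C@@H](OC(C)=O)C[C@]2(C)[C@H]1CCC(C)=O
F4 | step 20 | allyl 2β-acetoxylabda-8(17),13Z-dien-15-oate | C=C1CC[C@H]2C(C)(C)C[C@@H](OC(C)=O)C[C@]2(C)[C@H]1CC/C(C)=C\C(=O)OCC=C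
A1 | alternative 1 | trans-fused octalin Diels–Alder adduct (2α-silyloxy, 8β-CH2OPMB, 9β-CO2Me, C6=C7) | COc1ccc(COC[C@H]2C=C[C@H]3C(C)(C)C[C@H](O[Si](C)(C)C(C)(C)C)C[C@]3(C)[C@H]2C(=O)OC)cc1
A2 | alternative 1 | methyl (2E,8E,10E)-5-(tert-butyldimethylsilyloxy)-12-(4-methoxybenzyloxy)-3,7,7-trimethyldodeca-2,8,10-trienoate | COc1ccc(COC/C=C/C=C/C(C)(C)C[C@H](O[Si](C)(C)C(C)(C)C)C/C(C)=C/C(=O)OC)cc1
A3 | alternative 2 | tricyclic cyclobutane photoadduct (C2 ketone, C8 dioxolane, cyclobutane C1–C10–C9–C11) | O=C1CC(C)(C)[C@@H]2CCC3(OCCO3)[C@H]4[C@H](CC#C[Si](C)(C)C)[C@@H]1[C@@]24C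
A4 | alternative 2 | 3,5,5-trimethyl-4-{2-[2-((E)-5-(trimethylsilyl)pent-1-en-4-yn-1-yl)-1,3-dioxolan-2-yl]ethyl}cyclohex-2-en-1-one | O=C1C=C(C)[C@@H](CCC2(OCCO2)/C=C/CC#C[Si](C)(C)C)C(C)(C)C1
A5 | alternative 3 | methyl 9-epi-2-oxo-8-(tert-butyldimethylsilyloxy)-17-norlabda-7,13E-dien-15-oate | CC(C)(C)[Si](C)(C)OC1=CC[C@H]2C(C)(C)CC(=O)C[C@]2(C)[C@@H]1CC/C(C)=C/C(=O)OC
A6 | alternative 3 | methyl (E)-5-{4-[2-(tert-butyldimethylsilyloxy)prop-2-en-1-yl]-4,6,6-trimethyl-2-oxobicyclo[3.1.1]heptan-3-yl}-3-methylpent-2-enoate | O=C1[C@@H]2C[C@@H](C2(C)C)[C@](C)(CC(=C)O[Si](C)(C)C(C)(C)C)[C@@H]1CC/C(C)=C/C(=O)OC
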